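The target is a 1,2-divinylcyclohexane (isopropenyl on C5, enol acetate arm on quaternary C10; germacrane numbering), so its ring bond C5–C10 is made last by a Cope rearrangement of a 2-acetoxygermacra-1(10),4-dienolide, which also sets C5, C10 and the Z enol acetate. The key step makes that ten-membered ring and its γ-lactone in one flask from two open-chain pieces: allylboration–lactonisation joins C7 to C6, then nickel-catalysed decarboxylative alkenylation joins C9 to C10. It exploits the C7–C11(=C13) allyl unit of the α-methylene lactone and the C8/C9 diol, read as D-tartrate. The partners are an iodo-dienal acetate and a borylmethyl enoate carrying a dioxolane N-acyloxyphthalimide.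

Key step: step 12

Remark: atoms carry germacrane/elemane numbers (C1=C2 enol acetate arm and C14 methyl on C10; C3=C4(C15) isopropenyl on C5; ring C5–C10; C6–O–C12 lactone with C11=C13), and the exocyclic methylene lactone is assumed to tolerate steps 12–16 unprotected.

Step 1
Reactants: 1 methyl 3-methylbut-2-enoate
Product: 2 tert-butyl[(1-methoxy-3-methylbuta-1,3-dien-1-yl)oxy]dimethylsilane
Conditions: LiN(iPr)2, THF, −78 °C; TBSCl, DMPU, −78 °C to rt
Reagents that add atoms: tert-butyldimethylsilyl chloride CC(C)(C)[Si](C)(C)Cl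
Why: γ-Deprotonation of the senecioate and O-silylation of the cross-conjugated lithium dienolate (silyl ketene acetal formation) give the nucleophile for a vinylogous Mukaiyama aldol, with no stereocentre formed.

Step 2
Reactants: 2 tert-butyl[(1-methoxy-3-methylbuta-1,3-dien-1-yl)oxy]dimethylsilane; 3 but-2-ynal
Product: 4 methyl (2E,5R)-5-hydroxy-3-methyloct-2-en-6-ynoate
Conditions: SiCl4 (1.1 equiv), (R,R)-binaphthyldiamine-derived bisphosphoramide (5 mol %), iPr2NEt (10 mol %), CH2Cl2, −78 °C; aq. NaHCO3
Reagents that add atoms: none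
Why: In the Lewis-base-activated SiCl4 vinylogous Mukaiyama aldol the dienolate attacks the conjugated aldehyde through its γ-carbon to give the (E)-enoate, and the chiral bisphosphoramide–silicon cation is chosen to expose the aldehyde face that gives the 5R carbinol (later C2, which controls the enol acetate geometry).

Step 3
Reactants: 4 methyl (2E,5R)-5-hydroxy-3-methyloct-2-en-6-ynoate
Product: 5 (2E,5R)-3-methyloct-2-en-6-yne-1,5-diol
Conditions: iBu2AlH (3 equiv), CH2Cl2, −78 to 0 °C; aq. potassium sodium tartrate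
Reagents that add atoms: none
Why: Aluminium hydride 1,2-reduction of the conjugated ester stops at the allylic alcohol and leaves the alkyne, the trisubstituted alkene and the carbinol stereocentre untouched.

Step 4
Reactants: 5 (2E,5R)-3-methyloct-2-en-6-yne-1,5-diol
Product: 6 (2E,5R,6E)-7-iodo-3-methylocta-2,6-diene-1,5-diol
Conditions: Cp2Zr(H)Cl (3.3 equiv), THF, rt; I2, 0 °C
Reagents that add atoms: iodine II
Why: Hydrozirconation is a syn addition that places zirconium on the methyl-bearing alkyne carbon, away from the bulky C5 zirconium alkoxide, and iodinolysis with retention gives the (E)-2-iodoalkene (hydrozirconation–iodination).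

Step 5
Reactants: 6 (2E,5R,6E)-7-iodo-3-methylocta-2,6-diene-1,5-diol
Product: 7 (2E,5R,6E)-5-hydroxy-7-iodo-3-methylocta-2,6-dienal
Conditions: TEMPO (10 mol %), PhI(OAc)2, CH2Cl2, rt
Reagents that add atoms: none
Why: The oxoammonium (TEMPO) oxidation is selective for the unhindered primary allylic alcohol over the secondary one and gives the (E)-enal without touching the alkenyl iodide.

Step 6
Reactants: 7 (2E,5R,6E)-5-hydroxy-7-iodo-3-methylocta-2,6-dienal
Product: 8 (2E,5R,6E)-7-iodo-3-methyl-1-oxoocta-2,6-dien-5-yl acetate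
Conditions: Ac2O, pyridine, DMAP (5 mol %), CH2Cl2, 0 °C
Reagents that add atoms: acetic anhydride CC(=O)OC(C)=O
Why: DMAP-catalysed acylation of the remaining secondary alcohol installs the C2 acetate of the target with retention at the stereocentre.

Step 7
Reactants: 9 ethyl 2-(diphenoxyphosphoryl)acetate
Product: 10 ethyl 2-(diphenoxyphosphoryl)-3-(4,4,5,5-tetramethyl-1,3,2-dioxaborolan-2-yl)propanoate (racemic)
Conditions: NaH, THF/DMF, 0 °C; ICH2Bpin, 0 °C to rt
Reagents that add atoms: 2-(iodomethyl)-4,4,5,5-tetramethyl-1,3,2-dioxaborolane ICB1OC(C)(C)C(C)(C)O1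
Why: The sodium phosphonoacetate is C-alkylated by the α-iodomethyl boronate (substitution through the boron ate complex and 1,2-shift), and the diaryl phosphonate is kept for a Z-selective Horner–Wadsworth–Emmons reaction.

Step 8
Reactants: 11 dimethyl (4S,5S)-2,2-dimethyl-1,3-dioxolane-4,5-dicarboxylate (from D-tartaric acid)
Product: 12 methyl (4S,5S)-5-formyl-2,2-dimethyl-1,3-dioxolane-4-carboxylate
Conditions: iBu2AlH (1.05 equiv), toluene, −78 °C; aq. potassium sodium tartrate; used crude
Reagents that add atoms: none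
Why: One equivalent of iBu2AlH at −78 °C reduces one of the two equivalent esters of the C2-symmetric diester to the aldehyde through a stable aluminium hemiacetal, so both tartrate stereocentres (later C8 and C9) are retained.

Step 9
Reactants: 12 methyl (4S,5S)-5-formyl-2,2-dimethyl-1,3-dioxolane-4-carboxylate; 10 ethyl 2-(diphenoxyphosphoryl)-3-(4,4,5,5-tetramethyl-1,3,2-dioxaborolan-2-yl)propanoate
Product: 13 ethyl (2Z)-3-[(4R,5S)-5-(methoxycarbonyl)-2,2-dimethyl-1,3-dioxolan-4-yl]-2-[(4,4,5,5-tetramethyl-1,3,2-dioxaborolan-2-yl)methyl]prop-2-enoate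
Conditions: 10, NaH, THF, −78 °C; then 12, −78 to −20 °C
Reagents that add atoms: none
Why: The diaryl phosphonate variant of the Horner–Wadsworth–Emmons reaction is kinetically Z-selective, which puts the ester cis to the dioxolane (the geometry needed for an anti allylboration), and the α-alkoxy stereocentre is not epimerised at low temperature.

Step 10
Reactants: 13 ethyl (2Z)-3-[(4R,5S)-5-(methoxycarbonyl)-2,2-dimethyl-1,3-dioxolan-4-yl]-2-[(4,4,5,5-tetramethyl-1,3,2-dioxaborolan-2-yl)methyl]prop-2-enoate
Product: 14 (4S,5R)-5-[(1Z)-3-ethoxy-3-oxo-2-[(4,4,5,5-tetramethyl-1,3,2-dioxaborolan-2-yl)methyl]prop-1-en-1-yl]-2,2-dimethyl-1,3-dioxolane-4-carboxylic acid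
Conditions: LiOH·H2O (1.05 equiv), THF/H2O, 0 °C; 1 M HCl to pH 4
Reagents that add atoms: lithium hydroxide [Li+].[OH-]
Why: The α-alkoxy methyl ester is saponified much faster than the hindered conjugated ethyl ester, which frees the carboxyl group on the future C9 for activation (chemoselective ester hydrolysis).

Step 11
Reactants: 14 (4S,5R)-5-[(1Z)-3-ethoxy-3-oxo-2-[(4,4,5,5-tetramethyl-1,3,2-dioxaborolan-2-yl)methyl]prop-1-en-1-yl]-2,2-dimethyl-1,3-dioxolane-4-carboxylic acid
Product: 15 1,3-dioxoisoindolin-2-yl (4S,5R)-5-[(1Z)-3-ethoxy-3-oxo-2-[(4,4,5,5-tetramethyl-1,3,2-dioxaborolan-2-yl)methyl]prop-1-en-1-yl]-2,2-dimethyl-1,3-dioxolane-4-carboxylate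
Conditions: N-hydroxyphthalimide, N,N′-diisopropylcarbodiimide, DMAP (5 mol %), CH2Cl2, 0 °C to rt
Reagents that add atoms: N-hydroxyphthalimide O=C1c2ccccc2C(=O)N1O
Why: Carbodiimide coupling with N-hydroxyphthalimide converts the acid into the redox-active ester needed for decarboxylative nickel coupling, under neutral conditions that spare the allylboronate.

Step 12
Reactants: 8 (2E,5R,6E)-7-iodo-3-methyl-1-oxoocta-2,6-dien-5-yl acetate; 15 1,3-dioxoisoindolin-2-yl (4S,5R)-5-[(1Z)-3-ethoxy-3-oxo-2-[(4,4,5,5-tetramethyl-1,3,2-dioxaborolan-2-yl)methyl]prop-1-en-1-yl]-2,2-dimethyl-1,3-dioxolane-4-carboxylate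
Product: 17 (1(10)E,2R,4E,6R,7S,8R,9R)-2-acetoxy-8,9-(isopropylidenedioxy)germacra-1(10),4,11(13)-trien-12,6-olide, via iodo-lactone active ester 16 (not isolated)
Conditions: Sc(OTf)3 (10 mol %), toluene, −20 °C to rt, 0.2 M; then, in the same flask without work-up, DMA to 3 mM, NiBr2(dme) (20 mol %), 4,4′-di-tert-butyl-2,2′-bipyridine (22 mol %), Zn dust (3 equiv), rt
Reagents that add atoms: none
Why: Sc(OTf)3 activates the pinacol boronate of 15 for allylboration of C6, the only aldehyde present; in the closed Zimmerman–Traxler chair the (Z)-enoate keeps C8 equatorial, which gives the anti adduct, and the resulting borate closes the γ-lactone by 5-exo-trig acyl substitution at the ethyl ester to give 16 (closest known type: Lewis-acid-catalysed allylboration–lactonisation of 2-alkoxycarbonyl allylboronates). After dilution, zerovalent nickel inserts into the alkenyl iodide, zinc-driven single-electron reduction of the N-acyloxyphthalimide releases CO2 and the C9 dioxolanyl radical, and capture by the tethered alkenylnickel followed by C(sp3)–C(sp2) reductive elimination closes the ten-membered carbocycle (closest known type: nickel-catalysed decarboxylative alkenylation of redox-active esters, here run as a ring closure). C7 is set by attack on the alkene face anti to the C8–O bond in the conformer that holds H8 in the alkene plane (allylic 1,3-strain with the cis ester), C6 follows from the chair, and C9 re-forms trans to the C8 substituent on the dioxolane ring, as tartrate-derived dioxolanyl radicals do. The step needs cross-selectivity between two bifunctional partners, and this is built in: 15 holds no aldehyde or halide and 8 no boronate or active ester, so neither can react with itself. Ring closure against dimerisation should be favoured by high dilution and by the two (E)-alkenes that stiffen the tether.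

Step 13
Reactants: 17 (1(10)E,2R,4E,6R,7S,8R,9R)-2-acetoxy-8,9-(isopropylidenedioxy)germacra-1(10),4,11(13)-trien-12,6-olide
Product: 18 (1(10)E,2R,4E,6R,7R,8R,9R)-2-acetoxy-8,9-dihydroxygermacra-1(10),4,11(13)-trien-12,6-olide
Conditions: AcOH/H2O/THF 3:1:1, 40 °C
Reagents that add atoms: none
Why: Mild aqueous acid hydrolyses the isopropylidene ketal to the 8,9-diol, the acid being kept weak to avoid transannular cyclisation of the germacradiene and loss of the acetate.

Step 14
Reactants: 18 (1(10)E,2R,4E,6R,7R,8R,9R)-2-acetoxy-8,9-dihydroxygermacra-1(10),4,11(13)-trien-12,6-olide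
Product: 19 (1(10)E,2R,4E,6R,7R,8R,9R)-2,9-diacetoxy-8-hydroxygermacra-1(10),4,11(13)-trien-12,6-olide
Conditions: Ac2O (1.1 equiv), pyridine, CH2Cl2, −20 °C
Reagents that add atoms: acetic anhydride CC(=O)OC(C)=O
Why: The allylic C9 hydroxyl, flanked by the sp2 carbon C10, is less hindered than the C8 hydroxyl between two sp3 methines, so a slight excess of anhydride at low temperature should acetylate C9 first (kinetic site-selective acylation).

Step 15
Reactants: 19 (1(10)E,2R,4E,6R,7R,8R,9R)-2,9-diacetoxy-8-hydroxygermacra-1(10),4,11(13)-trien-12,6-olide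
Product: 20 (1(10)E,2R,4E,6R,7S,8R,9R)-2,9-diacetoxy-8-angeloyloxygermacra-1(10),4,11(13)-trien-12,6-olide
Conditions: angelic acid, 2,4,6-trichlorobenzoyl chloride, Et3N, toluene, rt; then 19, DMAP, 40 °C
Reagents that add atoms: angelic acid C/C=C(/C)C(=O)O
Why: Yamaguchi esterification through the mixed 2,4,6-trichlorobenzoic anhydride acylates the remaining hindered C8 hydroxyl with angelic acid under conditions that limit Z-to-E isomerisation of the angelate.

Step 16
Reactants: 20 (1(10)E,2R,4E,6R,7S,8R,9R)-2,9-diacetoxy-8-angeloyloxygermacra-1(10),4,11(13)-trien-12,6-olide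
Product: 21 (5S,6R,7S,8R,9R,10S)-2,9-diacetoxy-8-angeloyloxyelema-1(Z),3,11(13)-trien-12,6-olide (target CNP0582479.1)
Conditions: toluene (degassed, BHT), 140 °C, sealed tube
Reagents that add atoms: none
Why: Thermal Cope rearrangement through the chair transition state of the crossed conformer of the (E,E)-1,5-diene forms C5–C10 and cleaves C2–C3, so the equatorial ring carbons C6 and C9 fix C5 (S) and C10 (S) trans to each other, the C2 acetate, axial in that chair, becomes the (Z)-enol acetate, and C3/C4/C15 become the isopropenyl group, with strain release and the enol ester as driving force.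

Compound list
1 | methyl 3-methylbut-2-enoate | COC(=O)C=C(C)C | starting material
2 | tert-butyl[(1-methoxy-3-methylbuta-1,3-dien-1-yl)oxy]dimethylsilane (ketene acetal geometry not defined) | C=C(C)C=C(OC)O[Si](C)(C)C(C)(C)C | intermediate
3 | but-2-ynal | CC#CC=O | starting material
4 | methyl (2E,5R)-5-hydroxy-3-methyloct-2-en-6-ynoate | COC(=O)/C=C(\C)C[C@@H](O)C#CC | intermediate
5 | (2E,5R)-3-methyloct-2-en-6-yne-1,5-diol | OC/C=C(\C)C[C@@H](O)C#CC | intermediate
6 | (2E,5R,6E)-7-iodo-3-methylocta-2,6-diene-1,5-diol | OC/C=C(\C)C[C@@H](O)/C=C(\C)I | intermediate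
7 | (2E,5R,6E)-5-hydroxy-7-iodo-3-methylocta-2,6-dienal | O=C/C=C(\C)C[C@@H](O)/C=C(\C)I | intermediate
8 | (2E,5R,6E)-7-iodo-3-methyl-1-oxoocta-2,6-dien-5-yl acetate | O=C/C=C(\C)C[C@@H](OC(C)=O)/C=C(\C)I | intermediate
9 | ethyl 2-(diphenoxyphosphoryl)acetate | CCOC(=O)CP(=O)(Oc1ccccc1)Oc1ccccc1 | starting material
10 | ethyl 2-(diphenoxyphosphoryl)-3-(4,4,5,5-tetramethyl-1,3,2-dioxaborolan-2-yl)propanoate (racemic) | CCOC(=O)C(CB1OC(C)(C)C(C)(C)O1)P(=O)(Oc1ccccc1)Oc1ccccc1 | intermediate
11 | dimethyl (4S,5S)-2,2-dimethyl-1,3-dioxolane-4,5-dicarboxylate | COC(=O)[C@H]1OC(C)(C)O[C@@H]1C(=O)OC | starting material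
12 | methyl (4S,5S)-5-formyl-2,2-dimethyl-1,3-dioxolane-4-carboxylate | COC(=O)[C@H]1OC(C)(C)O[C@@H]1C=O | intermediate
13 | ethyl (2Z)-3-[(4R,5S)-5-(methoxycarbonyl)-2,2-dimethyl-1,3-dioxolan-4-yl]-2-[(4,4,5,5-tetramethyl-1,3,2-dioxaborolan-2-yl)methyl]prop-2-enoate | CCOC(=O)/C(CB2OC(C)(C)C(C)(C)O2)=C\[C@H]1OC(C)(C)O[C@@H]1C(=O)OC | intermediate
14 | (4S,5R)-5-[(1Z)-3-ethoxy-3-oxo-2-[(4,4,5,5-tetramethyl-1,3,2-dioxaborolan-2-yl)methyl]prop-1-en-1-yl]-2,2-dimethyl-1,3-dioxolane-4-carboxylic acid | CCOC(=O)/C(CB2OC(C)(C)C(C)(C)O2)=C\[C@H]1OC(C)(C)O[C@@H]1C(=O)O | intermediate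
15 | 1,3-dioxoisoindolin-2-yl ester of 14 (N-acyloxyphthalimide) | CCOC(=O)/C(CB2OC(C)(C)C(C)(C)O2)=C\[C@H]1OC(C)(C)O[C@@H]1C(=O)ON3C(=O)c4ccccc4C3=O | intermediate
16 | iodo-lactone active ester: 1,3-dioxoisoindolin-2-yl (4S,5R)-5-{(2R,3S)-2-[(1E,4R,5E)-4-acetoxy-6-iodo-2-methylhepta-1,5-dien-1-yl]-4-methylidene-5-oxooxolan-3-yl}-2,2-dimethyl-1,3-dioxolane-4-carboxylate | C=C1C(=O)O[C@H](/C=C(\C)C[C@@H](OC(C)=O)/C=C(\C)I)[C@H]1[C@H]2OC(C)(C)O[C@@H]2C(=O)ON3C(=O)c4ccccc4C3=O | intermediate
17 | (1(10)E,2R,4E,6R,7S,8R,9R)-2-acetoxy-8,9-(isopropylidenedioxy)germacra-1(10),4,11(13)-trien-12,6-olide | C=C1C(=O)O[C@@H]2/C=C(\C)C[C@@H](OC(C)=O)/C=C(\C)[C@H]3OC(C)(C)O[C@@H]3[C@@H]12 | intermediate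
18 | (1(10)E,2R,4E,6R,7R,8R,9R)-2-acetoxy-8,9-dihydroxygermacra-1(10),4,11(13)-trien-12,6-olide | C=C1C(=O)O[C@@H]2/C=C(\C)C[C@@H](OC(C)=O)/C=C(\C)[C@@H](O)[C@H](O)[C@@H]12 | intermediate
19 | (1(10)E,2R,4E,6R,7R,8R,9R)-2,9-diacetoxy-8-hydroxygermacra-1(10),4,11(13)-trien-12,6-olide | C=C1C(=O)O[C@@H]2/C=C(\C)C[C@@H](OC(C)=O)/C=C(\C)[C@@H](OC(C)=O)[C@H](O)[C@@H]12 | intermediate
20 | (1(10)E,2R,4E,6R,7S,8R,9R)-2,9-diacetoxy-8-angeloyloxygermacra-1(10),4,11(13)-trien-12,6-olide | C=C1C(=O)O[C@@H]2/C=C(\C)C[C@@H](OC(C)=O)/C=C(\C)[C@@H](OC(C)=O)[C@H](OC(=O)/C(C)=C\C)[C@@H]12 | intermediate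
21 | (5S,6R,7S,8R,9R,10S)-2,9-diacetoxy-8-angeloyloxyelema-1(Z),3,11(13)-trien-12,6-olide | C=C1C(=O)O[C@H]2[C@H]1[C@@H](OC(=O)/C(C)=C\C)[C@H](OC(C)=O)[C@@](C)(/C=C\OC(C)=O)[C@@H]2C(=C)C | target

Total step count: 16. Longest linear sequence: 11 steps (steps 1–6, then 12–16).

Steps most likely to fail, in order of risk:

Step 12. During the ring closure the C9 radical may be captured by another molecule (dimers, oligomers) or reduced before it meets the tethered alkenylnickel, and zerovalent nickel may ionise the allylic C2 acetate. The fallback inverts the order of the two bond formations and runs them as two operations, so that the ring is closed by the allylboration instead. It sets out from 8 and 15: intermolecular decarboxylative alkenylation (NiBr2(dme), 4,4′-di-tert-butyl-2,2′-bipyridine, Zn, DMA, 0.1 M, rt; boronate and enal do not react at rt without Lewis acid) should give the open-chain C9–C10 coupled boronate dienal F1. Sc(OTf)3 (20 mol %) in toluene at 2 mM would then close the ten-membered ring by intramolecular allylboration–lactonisation through the same chair, which comes back to the route at 17.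

Step 16. The C2 acetate has to sit axial in the chair, so the rearrangement may stall at equilibrium or leak through a boat (E enol acetate), and long heating may isomerise the angelate or shift the allylic acetates. The fallback moves the rearrangement to an earlier, sturdier compound and acylates afterwards. It sets out from 17: heating the acetonide (toluene, 130 °C), which has no angelate and whose trans-dioxolane already holds O8/O9 as in the product, should give the elemanolide 8,9-acetonide F2. Ketal hydrolysis (AcOH/H2O) gives the elemanolide 8,9-diol F3; Yamaguchi esterification with angelic acid at the C8 hydroxyl, now clearly the less hindered one because C9 is neopentylic, gives the 8-angelate 9-alcohol F4; acetylation of C9 (Ac2O, Sc(OTf)3 cat., MeCN, −20 °C) comes back to the route at 21.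

Step 14. Site selectivity between the two secondary hydroxyls may be poor or inverted, and the acetyl group may migrate between them. The fallback reverses the order of the two acylations. It sets out from 18: if acetylation shows C8 to be the more reactive site, Yamaguchi esterification with one equivalent of the angelic mixed anhydride is run first to give the germacranolide 8-angelate 9-alcohol F5, and acetylation of the C9 hydroxyl (Ac2O, DMAP) then comes back to the route at 20.

Further compounds
F1 | step 12 | open-chain C9–C10 coupled (Z)-borylmethyl enoate dienal (2R,8R,9R) | CCOC(=O)/C(CB2OC(C)(C)C(C)(C)O2)=C\[C@H]1OC(C)(C)O[C@@H]1/C(C)=C/[C@H](OC(C)=O)C/C(C)=C/C=O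
F2 | step 16 | (5S,6R,7S,8R,9R,10S)-2-acetoxy-8,9-(isopropylidenedioxy)elema-1(Z),3,11(13)-trien-12,6-olide | C=C1C(=O)O[C@H]2[C@H]1[C@H]3OC(C)(C)O[C@@H]3[C@@](C)(/C=C\OC(C)=O)[C@@H]2C(=C)C
F3 | step 16 | (5S,6R,7R,8R,9R,10S)-2-acetoxy-8,9-dihydroxyelema-1(Z),3,11(13)-trien-12,6-olide | C=C1C(=O)O[C@H]2[C@H]1[C@@H](O)[C@H](O)[C@@](C)(/C=C\OC(C)=O)[C@@H]2C(=C)C
F4 | step 16 | (5S,6R,7S,8R,9R,10S)-2-acetoxy-8-angeloyloxy-9-hydroxyelema-1(Z),3,11(13)-trien-12,6-olide | C=C1C(=O)O[C@H]2[C@H]1[C@@H](OC(=O)/C(C)=C\C)[C@H](O)[C@@](C)(/C=C\OC(C)=O)[C@@H]2C(=C)C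
F5 | step 14 | (1(10)E,2R,4E,6R,7S,8R,9R)-2-acetoxy-8-angeloyloxy-9-hydroxygermacra-1(10),4,11(13)-trien-12,6-olide | C=C1C(=O)O[C@@H]2/C=C(\C)C[C@@H](OC(C)=O)/C=C(\C)[C@@H](O)[C@H](OC(=O)/C(C)=C\C)[C@@H]12
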